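**Retrosynthetic overview**

1. The target is a trans-3,4-dibenzyl-γ-butyrolactone (ring A: O1, C2(=O), C3, C4, C5). Ring B (on the C4 benzyl) carries the anti 7S,8S arm C7–C8–C9 ending in ring D; ring C (on the C3 benzyl) carries the syn 7'S,8'R arm ending in ring E.
2. The strategy rests on the O1–C5 bond and the lone stereocentre C4 of ring A. Both map onto a 3-(arylmethyl)cyclobutanone: oxygen insertion into one of its two CH2–C(=O) bonds makes ring A and sets C4 in one step.
3. Disconnections: C3–CH2(ring C) by trans-selective lactone enolate alkylation with a ring C benzylic bromide; the cyclobutanone from the eugenol allyl group by dichloroketene [2+2] cycloaddition and dechlorination; C7–C8 and C7'–C8' by an anti and a syn auxiliary aldol reaction of one eugenol-derived arylacetyl imide with O-benzylvanillin.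
4. Ring order: the four arenes are bought; the cyclobutanone is built on ring B and then expanded to ring A, the only ring that is made. Phenols travel as benzyl ethers and arm hydroxyls as silyl ethers, removed last by fluoride and hydrogenolysis.

Key step: step 12

Assumption: the sense of induction of the phosphoric acid in step 12 is taken from the 3-substituted cyclobutanone series and is to be checked on 3-benzylcyclobutanone; should the model lactone prove (R), the enantiomeric (S)-acid is used with everything else unchanged.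

Abbreviations: Bn = benzyl, TBS = tert-butyldimethylsilyl, TMS = trimethylsilyl.

**Route**

Step 1
Reactants: 1 eugenol
Product: 2 5-allyl-2-hydroxy-3-methoxybenzaldehyde
Conditions: MgCl2, Et3N, (CH2O)n, MeCN, reflux; aq. HCl
Reagents that add atoms: paraformaldehyde (as formaldehyde), C=O
Why: Magnesium-phenoxide-directed ortho-formylation (Casnati–Skattebøl reaction) can only strike the single free position ortho to the phenol and leaves the allyl group untouched.

Step 2
Reactants: 2 5-allyl-2-hydroxy-3-methoxybenzaldehyde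
Product: 3 5-allyl-2-(benzyloxy)-3-methoxybenzaldehyde
Conditions: BnBr, K2CO3, DMF, rt
Reagents that add atoms: benzyl bromide, BrCc1ccccc1
Why: Williamson etherification of the phenoxide gives a benzyl ether that should survive every later step and is removed last by hydrogenolysis.

Step 3
Reactants: 3 5-allyl-2-(benzyloxy)-3-methoxybenzaldehyde
Product: 4 5-allyl-2-(benzyloxy)-1-methoxy-3-(2-methoxyvinyl)benzene (E/Z mixture)
Conditions: Ph3P(CH2OMe)Cl, KOtBu, THF, 0 °C to rt
Reagents that add atoms: (methoxymethyl)triphenylphosphonium chloride, COC[P+](c1ccccc1)(c1ccccc1)c1ccccc1.[Cl-]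
Why: Wittig olefination of the non-enolisable aldehyde with the methoxymethylene ylide gives the one-carbon-homologated enol ether, whose E/Z ratio is irrelevant.

Step 4
Reactants: 4 enol ether
Product: 5 2-[5-allyl-2-(benzyloxy)-3-methoxyphenyl]acetaldehyde
Conditions: 2 M aq. HCl, THF, 60 °C
Reagents that add atoms: water, O
Why: Acid-catalysed enol ether hydrolysis (C-protonation, then hemiacetal collapse) unmasks the arylacetaldehyde without touching the allyl group or the benzyl ether.

Step 5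
Reactants: 5 arylacetaldehyde
Product: 6 2-[5-allyl-2-(benzyloxy)-3-methoxyphenyl]acetic acid
Conditions: NaClO2, NaH2PO4, 2-methyl-2-butene, tBuOH/H2O, rt
Reagents that add atoms: sodium chlorite, [Na+].[O-]Cl=O
Why: Pinnick oxidation converts the aldehyde into the acid under buffered conditions, with 2-methyl-2-butene scavenging HOCl so that the allyl group and the electron-rich ring are not chlorinated.

Step 6
Reactants: 6 arylacetic acid; 7 (S)-4-benzyl-2-oxazolidinone
Product: 9 (S)-4-benzyl-3-{2-[5-allyl-2-(benzyloxy)-3-methoxyphenyl]acetyl}oxazolidin-2-one, via mixed pivalic anhydride 8 (not isolated)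
Conditions: PivCl, Et3N, THF, −20 °C; then 7, LiCl, rt
Reagents that add atoms: none
Why: Mixed-anhydride N-acylation of the oxazolidinone under LiCl/Et3N activation gives the one imide that serves as aldol donor for both arms.

Step 7
Reactants: 9 arylacetyl imide; 10 O-benzylvanillin
Product: 11 (S)-4-benzyl-3-[(2R,3S)-2-(5-allyl-2-benzyloxy-3-methoxyphenyl)-3-(4-benzyloxy-3-methoxyphenyl)-3-(trimethylsilyloxy)propanoyl]oxazolidin-2-one
Conditions: MgCl2 (0.2 equiv), Et3N, TMSCl, EtOAc, rt
Reagents that add atoms: chlorotrimethylsilane, C[Si](C)(C)Cl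
Why: Magnesium-halide-catalysed direct anti-aldol of an N-acyloxazolidinone: soft enolisation gives the chelated Z-magnesium enolate, the aromatic aldehyde adds through a boat-type transition state to the face away from the auxiliary benzyl group (the α-facial sense of enolate alkylation), and silylation turns the catalyst over, which should set C8 and C7 as the anti 7S,8S pair.

Step 8
Reactants: 11 silylated anti-aldol adduct
Product: 13 (1S,2S)-2-[5-allyl-2-(benzyloxy)-3-methoxyphenyl]-1-[4-(benzyloxy)-3-methoxyphenyl]propane-1,3-diol, via C7 trimethylsilyl ether alcohol 12 (not isolated)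
Conditions: LiBH4, MeOH (1 equiv), Et2O, 0 °C; then K2CO3, MeOH, rt
Reagents that add atoms: none
Why: Reductive auxiliary cleavage by LiBH4 at the exocyclic imide carbonyl, run on the silyl-masked aldol so that retro-aldol cannot occur, followed by methanolysis of the TMS ether; no stereocentre is touched.

Step 9
Reactants: 13 anti diol
Product: 14 bis-TBS ether of 13: (1S,2S)-2-[5-allyl-2-(benzyloxy)-3-methoxyphenyl]-1-[4-(benzyloxy)-3-methoxyphenyl]-1,3-bis(tert-butyldimethylsilyloxy)propane
Conditions: TBSOTf (2.5 equiv), 2,6-lutidine, CH2Cl2, −78 to 0 °C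
Reagents that add atoms: tert-butyldimethylsilyl triflate, CC(C)(C)[Si](C)(C)OS(=O)(=O)C(F)(F)F
Why: Silyl ether formation with the silyl triflate and 2,6-lutidine is strong enough to cap both the primary and the hindered benzylic secondary hydroxyl.

Step 10
Reactants: 14 bis-TBS allyl arene; 15 trichloroacetyl chloride
Product: 17 2,2-dichloro-3-{4-(benzyloxy)-3-methoxy-5-[(1S,2S)-1,3-bis(TBS-oxy)-1-(4-benzyloxy-3-methoxyphenyl)propan-2-yl]benzyl}cyclobutan-1-one (both epimers at the ring CH), via dichloroketene 16 (not isolated)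
Conditions: Zn–Cu couple, Et2O/DME, sonication, rt
Reagents that add atoms: none
Why: Dichloroketene generated by zinc dehalogenation undergoes thermal [2+2] cycloaddition with the terminal alkene, its carbonyl carbon bonding to the CH2 terminus; the new ring stereocentre is uncontrolled and is erased in step 11.

Step 11
Reactants: 17 dichlorocyclobutanone
Product: 18 3-{4-(benzyloxy)-3-methoxy-5-[(1S,2S)-1,3-bis(TBS-oxy)-1-(4-benzyloxy-3-methoxyphenyl)propan-2-yl]benzyl}cyclobutan-1-one
Conditions: Zn, NH4Cl, MeOH, rt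
Reagents that add atoms: none
Why: Reductive dehalogenation: zinc cleaves both α-C–Cl bonds through zinc enolates that NH4Cl protonates, mild enough for the silyl and benzyl ethers, and the ring CH ceases to be stereogenic.

Step 12
Reactants: 18 armed 3-(arylmethyl)cyclobutanone
Product: 20 (S)-4-{4-(benzyloxy)-3-methoxy-5-[(1S,2S)-1,3-bis(TBS-oxy)-1-(4-benzyloxy-3-methoxyphenyl)propan-2-yl]benzyl}dihydrofuran-2(3H)-one, via peroxy hemiketal 19 (not isolated)
Conditions: (R)-3,3'-di(pyren-1-yl)-H8-BINOL phosphoric acid (10 mol%), 30% aq. H2O2 (1.5 equiv), CHCl3, −40 °C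
Reagents that add atoms: hydrogen peroxide, OO
Why: The phosphoric acid hydrogen-bonds both ketone 18 and H2O2, peroxide adds to the strained carbonyl to give Criegee adduct 19, and the α-CH2 held antiperiplanar to the O–O bond shifts from carbon to oxygen with loss of water; the closest known reaction type is the chiral-phosphoric-acid-catalysed desymmetrising Baeyer–Villiger oxidation of 3-substituted cyclobutanones with aqueous H2O2. Ring A is not closed by a cyclisation but arises by expansion of the four-membered ring: peroxide addition forms O1–C2 and the 1,2-shift forms O1–C5. C4 becomes stereogenic in this step and its configuration is decided by the catalyst, whose chiral pocket fixes which of the two α-CH2 groups migrates. Because of the arm stereocentres these two CH2 groups are strictly diastereotopic rather than enantiotopic, but C8 and C7 lie five and six bonds from C4, so the catalyst and not the substrate should control the choice; a minor C4 epimer would be removed by chromatography here or after step 19. The step also needs chemoselectivity for the cyclobutanone over the electron-rich arenes, the benzyl ethers and the silyl ethers, which ring strain secures, since only the cyclobutanone forms a peroxy hemiketal under these conditions.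

Step 13
Reactants: 9 arylacetyl imide; 10 O-benzylvanillin
Product: 23 (S)-4-benzyl-3-[(2S,3S)-2-(5-allyl-2-benzyloxy-3-methoxyphenyl)-3-(4-benzyloxy-3-methoxyphenyl)-3-hydroxypropanoyl]oxazolidin-2-one, via Z-dibutylboron enolate 21 (not isolated), via dibutylboron aldolate 22 (not isolated)
Conditions: Bu2BOTf, iPr2NEt, CH2Cl2, −78 to 0 °C; then 10, −78 to 0 °C; then pH 7 buffer, MeOH, 30% H2O2, 0 °C
Reagents that add atoms: none
Why: Evans syn-aldol: the Z-boron enolate reacts through a chair Zimmerman–Traxler transition state on the enolate face away from the auxiliary benzyl group in the dipole-minimised imide conformation, which should set C8' and C7' as the syn 7'S,8'R pair.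

Step 14
Reactants: 23 syn-aldol adduct
Product: 24 (1S,2R)-2-[5-allyl-2-(benzyloxy)-3-methoxyphenyl]-1-[4-(benzyloxy)-3-methoxyphenyl]propane-1,3-diol
Conditions: LiBH4, MeOH (1 equiv), THF, 0 °C
Reagents that add atoms: none
Why: Reductive auxiliary cleavage by LiBH4 at the exocyclic imide carbonyl; low temperature and the boron-bound aldol oxygen should suppress retro-aldol, so both stereocentres are kept.

Step 15
Reactants: 24 syn diol
Product: 25 bis-TBS ether of 24: (1S,2R)-2-[5-allyl-2-(benzyloxy)-3-methoxyphenyl]-1-[4-(benzyloxy)-3-methoxyphenyl]-1,3-bis(tert-butyldimethylsilyloxy)propane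
Conditions: TBSOTf (2.5 equiv), 2,6-lutidine, CH2Cl2, −78 to 0 °C
Reagents that add atoms: tert-butyldimethylsilyl triflate, CC(C)(C)[Si](C)(C)OS(=O)(=O)C(F)(F)F
Why: Silyl ether formation as in step 9 caps both arm hydroxyls.

Step 16
Reactants: 25 bis-TBS allyl arene
Product: 26 (E)-prop-1-enyl isomer of 25
Conditions: RuHCl(CO)(PPh3)3 (5 mol%), toluene, 80 °C
Reagents that add atoms: none
Why: Ruthenium-hydride-catalysed olefin isomerisation (hydrometallation, then β-hydride elimination) moves the double bond into conjugation with ring C, mainly as the E isomer.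

Step 17
Reactants: 26 propenyl arene
Product: 28 {4-(benzyloxy)-3-methoxy-5-[(1S,2R)-1,3-bis(TBS-oxy)-1-(4-benzyloxy-3-methoxyphenyl)propan-2-yl]phenyl}methanol, via ozonide 27 (not isolated)
Conditions: O3, CH2Cl2, −78 °C; then NaBH4, MeOH, −78 to 0 °C
Reagents that add atoms: ozone, [O-][O+]=O
Why: Reductive ozonolysis: ozone cleaves the electron-rich styrenyl double bond faster than it attacks the arenes, and borohydride reduces the ozonide directly to the benzylic alcohol.

Step 18
Reactants: 28 benzylic alcohol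
Product: 29 4-(benzyloxy)-3-methoxy-5-[(1S,2R)-1,3-bis(TBS-oxy)-1-(4-benzyloxy-3-methoxyphenyl)propan-2-yl]benzyl bromide
Conditions: CBr4, PPh3, CH2Cl2, 0 °C
Reagents that add atoms: carbon tetrabromide, BrC(Br)(Br)Br
Why: Appel bromination converts the primary benzylic alcohol into the bromide under neutral conditions that spare the silyl ethers; the bromide is used at once.

Step 19
Reactants: 20 (S)-β-benzyl lactone; 29 ring C benzylic bromide
Product: 31 (3S,4S)-3-{4-(benzyloxy)-3-methoxy-5-[(1S,2R)-1,3-bis(TBS-oxy)-1-(4-benzyloxy-3-methoxyphenyl)propan-2-yl]benzyl}-4-{4-(benzyloxy)-3-methoxy-5-[(1S,2S)-1,3-bis(TBS-oxy)-1-(4-benzyloxy-3-methoxyphenyl)propan-2-yl]benzyl}dihydrofuran-2(3H)-one, via lithium enolate 30 (not isolated)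
Conditions: LiN(SiMe3)2, THF, −78 °C; then 29, DMPU, −78 to −30 °C
Reagents that add atoms: none
Why: Diastereoselective enolate alkylation: the lactone enolate is attacked by the benzylic bromide on the face anti to the C4 substituent, so the C3–CH2 bond forms trans to the ring B benzyl group and C3 is set as S by substrate control.

Step 20
Reactants: 31 fully protected lactone
Product: 32 tetra-O-benzyl ether of the target (all four arm hydroxyls free)
Conditions: Bu4NF, AcOH, THF, rt to 40 °C
Reagents that add atoms: none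
Why: Fluoride-mediated desilylation removes the four TBS groups, the acetic acid buffer protecting the lactone; C3 cannot be lost because trans is the thermodynamic isomer.

Step 21
Reactants: 32 tetra-O-benzyl tetraol
Product: 33 target, (3S,4S)-3-{4-hydroxy-3-[(1S,2R)-1,3-dihydroxy-1-(4-hydroxy-3-methoxyphenyl)propan-2-yl]-5-methoxybenzyl}-4-{4-hydroxy-3-[(1S,2S)-1,3-dihydroxy-1-(4-hydroxy-3-methoxyphenyl)propan-2-yl]-5-methoxybenzyl}dihydrofuran-2(3H)-one
Conditions: H2 (1 atm), Pd/C (10%), EtOAc/MeOH, rt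
Reagents that add atoms: none
Why: Catalytic hydrogenolysis cleaves the four aryl benzyl ethers under neutral conditions, under which the secondary benzylic alcohols should survive and acid-promoted closure to a phenylcoumaran is avoided.

**Compound list**

1 | eugenol | COc1cc(CC=C)ccc1O | starting material
2 | 5-allyl-2-hydroxy-3-methoxybenzaldehyde | COc1cc(CC=C)cc(C=O)c1O | intermediate
3 | 5-allyl-2-(benzyloxy)-3-methoxybenzaldehyde | COc1cc(CC=C)cc(C=O)c1OCc1ccccc1 | intermediate
4 | 5-allyl-2-(benzyloxy)-1-methoxy-3-(2-methoxyvinyl)benzene (E/Z mixture) | COC=Cc1cc(CC=C)cc(OC)c1OCc1ccccc1 | intermediate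
5 | 2-[5-allyl-2-(benzyloxy)-3-methoxyphenyl]acetaldehyde | O=CCc1cc(CC=C)cc(OC)c1OCc1ccccc1 | intermediate
6 | 2-[5-allyl-2-(benzyloxy)-3-methoxyphenyl]acetic acid | OC(=O)Cc1cc(CC=C)cc(OC)c1OCc1ccccc1 | intermediate
7 | (S)-4-benzyl-2-oxazolidinone | O=C1N[C@@H](Cc2ccccc2)CO1 | starting material
8 | mixed pivalic anhydride of acid 6 | CC(C)(C)C(=O)OC(=O)Cc1cc(CC=C)cc(OC)c1OCc1ccccc1 | intermediate (not isolated)
9 | (S)-4-benzyl-3-{2-[5-allyl-2-(benzyloxy)-3-methoxyphenyl]acetyl}oxazolidin-2-one | O=C(Cc1cc(CC=C)cc(OC)c1OCc1ccccc1)N1[C@@H](Cc2ccccc2)COC1=O | intermediate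
10 | O-benzylvanillin (4-benzyloxy-3-methoxybenzaldehyde) | COc1cc(C=O)ccc1OCc1ccccc1 | starting material
11 | anti-aldol adduct as TMS ether, (2R,3S) acyl chain on the (S)-auxiliary | COc1cc([C@@H](O[Si](C)(C)C)[C@H](C(=O)N2[C@@H](Cc3ccccc3)COC2=O)c2cc(CC=C)cc(OC)c2OCc2ccccc2)ccc1OCc1ccccc1 | intermediate
12 | (2S,3S)-2-(5-allyl-2-benzyloxy-3-methoxyphenyl)-3-(4-benzyloxy-3-methoxyphenyl)-3-(trimethylsilyloxy)propan-1-ol | COc1cc([C@@H](O[Si](C)(C)C)[C@H](CO)c2cc(CC=C)cc(OC)c2OCc2ccccc2)ccc1OCc1ccccc1 | intermediate (not isolated)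
13 | (1S,2S)-2-[5-allyl-2-(benzyloxy)-3-methoxyphenyl]-1-[4-(benzyloxy)-3-methoxyphenyl]propane-1,3-diol | COc1cc([C@@H](O)[C@H](CO)c2cc(CC=C)cc(OC)c2OCc2ccccc2)ccc1OCc1ccccc1 | intermediate
14 | bis-TBS ether of 13 | COc1cc([C@@H](O[Si](C)(C)C(C)(C)C)[C@H](CO[Si](C)(C)C(C)(C)C)c2cc(CC=C)cc(OC)c2OCc2ccccc2)ccc1OCc1ccccc1 | intermediate
15 | trichloroacetyl chloride | ClC(=O)C(Cl)(Cl)Cl | starting material
16 | dichloroketene | ClC(Cl)=C=O | intermediate (not isolated)
17 | 2,2-dichloro-3-(arylmethyl)cyclobutanone with the (7S,8S) bis-TBS arm (both epimers at the ring CH) | COc1cc([C@@H](O[Si](C)(C)C(C)(C)C)[C@H](CO[Si](C)(C)C(C)(C)C)c2cc(CC3CC(=O)C3(Cl)Cl)cc(OC)c2OCc2ccccc2)ccc1OCc1ccccc1 | intermediate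
18 | armed 3-(arylmethyl)cyclobutanone (key-step precursor) | COc1cc([C@@H](O[Si](C)(C)C(C)(C)C)[C@H](CO[Si](C)(C)C(C)(C)C)c2cc(CC3CC(=O)C3)cc(OC)c2OCc2ccccc2)ccc1OCc1ccccc1 | intermediate
19 | 1-hydroperoxy-3-(arylmethyl)cyclobutan-1-ol (Criegee adduct of 18) | COc1cc([C@@H](O[Si](C)(C)C(C)(C)C)[C@H](CO[Si](C)(C)C(C)(C)C)c2cc(CC3CC(O)(OO)C3)cc(OC)c2OCc2ccccc2)ccc1OCc1ccccc1 | intermediate (not isolated)
20 | armed (S)-4-(arylmethyl)dihydrofuran-2(3H)-one (key-step product) | COc1cc([C@@H](O[Si](C)(C)C(C)(C)C)[C@H](CO[Si](C)(C)C(C)(C)C)c2cc(C[C@@H]3COC(=O)C3)cc(OC)c2OCc2ccccc2)ccc1OCc1ccccc1 | intermediate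
21 | Z-dibutylboron enolate of imide 9 | CCCCB(CCCC)O/C(=C\c1cc(CC=C)cc(OC)c1OCc1ccccc1)N1[C@@H](Cc2ccccc2)COC1=O | intermediate (not isolated)
22 | dibutylboron aldolate of 23 | COc1cc([C@@H](OB(CCCC)CCCC)[C@@H](C(=O)N2[C@@H](Cc3ccccc3)COC2=O)c2cc(CC=C)cc(OC)c2OCc2ccccc2)ccc1OCc1ccccc1 | intermediate (not isolated)
23 | syn-aldol adduct, (2S,3S) acyl chain on the (S)-auxiliary | COc1cc([C@@H](O)[C@@H](C(=O)N2[C@@H](Cc3ccccc3)COC2=O)c2cc(CC=C)cc(OC)c2OCc2ccccc2)ccc1OCc1ccccc1 | intermediate
24 | (1S,2R)-2-[5-allyl-2-(benzyloxy)-3-methoxyphenyl]-1-[4-(benzyloxy)-3-methoxyphenyl]propane-1,3-diol | COc1cc([C@@H](O)[C@@H](CO)c2cc(CC=C)cc(OC)c2OCc2ccccc2)ccc1OCc1ccccc1 | intermediate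
25 | bis-TBS ether of 24 | COc1cc([C@@H](O[Si](C)(C)C(C)(C)C)[C@@H](CO[Si](C)(C)C(C)(C)C)c2cc(CC=C)cc(OC)c2OCc2ccccc2)ccc1OCc1ccccc1 | intermediate
26 | (E)-prop-1-enyl isomer of 25 | COc1cc([C@@H](O[Si](C)(C)C(C)(C)C)[C@@H](CO[Si](C)(C)C(C)(C)C)c2cc(/C=C/C)cc(OC)c2OCc2ccccc2)ccc1OCc1ccccc1 | intermediate
27 | 3-aryl-5-methyl-1,2,4-trioxolane (ozonide of 26) | COc1cc([C@@H](O[Si](C)(C)C(C)(C)C)[C@@H](CO[Si](C)(C)C(C)(C)C)c2cc(C3OOC(C)O3)cc(OC)c2OCc2ccccc2)ccc1OCc1ccccc1 | intermediate (not isolated)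
28 | ring C benzylic alcohol with the (7'S,8'R) bis-TBS arm | COc1cc([C@@H](O[Si](C)(C)C(C)(C)C)[C@@H](CO[Si](C)(C)C(C)(C)C)c2cc(CO)cc(OC)c2OCc2ccccc2)ccc1OCc1ccccc1 | intermediate
29 | ring C benzylic bromide with the (7'S,8'R) bis-TBS arm | COc1cc([C@@H](O[Si](C)(C)C(C)(C)C)[C@@H](CO[Si](C)(C)C(C)(C)C)c2cc(CBr)cc(OC)c2OCc2ccccc2)ccc1OCc1ccccc1 | intermediate
30 | lithium enolate of lactone 20 | COc1cc([C@@H](O[Si](C)(C)C(C)(C)C)[C@H](CO[Si](C)(C)C(C)(C)C)c2cc(C[C@@H]3COC(O[Li])=C3)cc(OC)c2OCc2ccccc2)ccc1OCc1ccccc1 | intermediate (not isolated)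
31 | (3S,4S)-trans-dibenzyl lactone, four phenols as Bn ethers and four arm hydroxyls as TBS ethers | COc1cc([C@@H](O[Si](C)(C)C(C)(C)C)[C@H](CO[Si](C)(C)C(C)(C)C)c2cc(C[C@@H]3COC(=O)[C@H]3Cc3cc(OC)c(OCc4ccccc4)c([C@H](CO[Si](C)(C)C(C)(C)C)[C@H](O[Si](C)(C)C(C)(C)C)c4ccc(OCc5ccccc5)c(OC)c4)c3)cc(OC)c2OCc2ccccc2)ccc1OCc1ccccc1 | intermediate
32 | tetra-O-benzyl ether of the target | COc1cc([C@@H](O)[C@H](CO)c2cc(C[C@@H]3COC(=O)[C@H]3Cc3cc(OC)c(OCc4ccccc4)c([C@H](CO)[C@H](O)c4ccc(OCc5ccccc5)c(OC)c4)c3)cc(OC)c2OCc2ccccc2)ccc1OCc1ccccc1 | intermediate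
33 | CNP0113972.1 | COc1cc([C@@H](O)[C@H](CO)c2cc(C[C@@H]3COC(=O)[C@H]3Cc3cc(OC)c(O)c([C@H](CO)[C@H](O)c4ccc(O)c(OC)c4)c3)cc(OC)c2O)ccc1O | target

**Step count and risks**

Total step count: 21. Longest linear sequence: 15 steps (1–6, 7–12, 19–21; the ring C branch 1–6, 13–18, 19–21 is equally long).

Three steps most likely to fail:

1. Step 12. The catalyst may discriminate poorly between the two α-CH2 groups in the 1,2-shift, since arylmethyl-substituted cyclobutanones are a less selective class for acid-catalysed oxygen insertion than aryl-substituted ones. The resulting C4 epimers would be hard to separate because the other stereocentres are remote. Fallback: C4 is set by auxiliary-controlled enolate alkylation instead of desymmetrisation; it sets out from alkene 14 and comes back at lactone 20. Hydroboration–oxidation of 14 (9-BBN; NaOH, H2O2) should give the 3-arylpropan-1-ol F1. TEMPO/PhI(OAc)2 oxidation in MeCN/H2O should give the 3-arylpropanoic acid F2. Pivaloyl mixed-anhydride coupling with (R)-4-benzyl-2-oxazolidinone should give the propanoyl imide F3. Alkylation of its sodium enolate (NaN(SiMe3)2, THF, −78 °C) with tert-butyl bromoacetate, on the face away from the auxiliary benzyl group, should give the succinate imide F4. LiBH4 should release the auxiliary and give the hydroxy tert-butyl ester F5, which closes to 20 with catalytic camphorsulfonic acid in toluene.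

2. Step 7. Reversible addition may erode the anti/syn ratio, or the acidic arylacetyl imide enolate may be silylated instead of adding to the aldehyde. Fallback: the arm is made by a syn-aldol reaction followed by inversion at C7; it sets out from acid 6 and comes back at bis-silyl ether 14. Coupling of 6 with (R)-4-benzyl-2-oxazolidinone (PivCl, Et3N, LiCl) should give the enantiomeric-auxiliary imide F6. Its dibutylboron syn-aldol reaction with 10 should give the (2R,3R) adduct F7, with C8 correct and C7 wrong. LiBH4 should give the (1R,2S) diol F8, and TBSCl/imidazole should silylate only the primary hydroxyl to give the mono-silyl ether F9. Mitsunobu esterification with 4-nitrobenzoic acid (PPh3, DIAD) should invert C7 and give the 4-nitrobenzoate F10. K2CO3/MeOH should give the (1S,2S) alcohol F11, and TBSOTf/2,6-lutidine then gives 14.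

3. Step 10. ZnCl2 may promote ionisation or loss of the benzylic silyl ether, and ketene oligomerisation may outrun cycloaddition to the unactivated terminal alkene. Fallback: a keteniminium [2+2] cycloaddition that needs neither zinc nor a dechlorination; it sets out from 14 and comes back at cyclobutanone 18, replacing steps 10 and 11. N,N-Dimethylacetamide, Tf2O and 2,4,6-collidine in 1,2-dichloroethane at 80 °C should give the cyclobutaniminium triflate F12, which aqueous NaHCO3 hydrolyses to 18.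

Further compounds

F1 | step 12 | 3-arylpropan-1-ol from hydroboration of 14 | COc1cc([C@@H](O[Si](C)(C)C(C)(C)C)[C@H](CO[Si](C)(C)C(C)(C)C)c2cc(CCCO)cc(OC)c2OCc2ccccc2)ccc1OCc1ccccc1
F2 | step 12 | 3-arylpropanoic acid | COc1cc([C@@H](O[Si](C)(C)C(C)(C)C)[C@H](CO[Si](C)(C)C(C)(C)C)c2cc(CCC(O)=O)cc(OC)c2OCc2ccccc2)ccc1OCc1ccccc1
F3 | step 12 | (R)-4-benzyl-3-(3-arylpropanoyl)oxazolidin-2-one | COc1cc([C@@H](O[Si](C)(C)C(C)(C)C)[C@H](CO[Si](C)(C)C(C)(C)C)c2cc(CCC(=O)N3[C@H](Cc4ccccc4)COC3=O)cc(OC)c2OCc2ccccc2)ccc1OCc1ccccc1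
F4 | step 12 | tert-butyl (S)-3-(arylmethyl)-4-oxo-4-[(R)-4-benzyl-2-oxooxazolidin-3-yl]butanoate | COc1cc([C@@H](O[Si](C)(C)C(C)(C)C)[C@H](CO[Si](C)(C)C(C)(C)C)c2cc(C[C@@H](CC(=O)OC(C)(C)C)C(=O)N3[C@H](Cc4ccccc4)COC3=O)cc(OC)c2OCc2ccccc2)ccc1OCc1ccccc1
F5 | step 12 | tert-butyl (S)-3-(arylmethyl)-4-hydroxybutanoate | COc1cc([C@@H](O[Si](C)(C)C(C)(C)C)[C@H](CO[Si](C)(C)C(C)(C)C)c2cc(C[C@H](CO)CC(=O)OC(C)(C)C)cc(OC)c2OCc2ccccc2)ccc1OCc1ccccc1
F6 | step 7 | (R)-4-benzyl-3-{2-[5-allyl-2-(benzyloxy)-3-methoxyphenyl]acetyl}oxazolidin-2-one | O=C(Cc1cc(CC=C)cc(OC)c1OCc1ccccc1)N1[C@H](Cc2ccccc2)COC1=O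
F7 | step 7 | syn-aldol adduct, (2R,3R) acyl chain on the (R)-auxiliary | COc1cc([C@H](O)[C@H](C(=O)N2[C@H](Cc3ccccc3)COC2=O)c2cc(CC=C)cc(OC)c2OCc2ccccc2)ccc1OCc1ccccc1
F8 | step 7 | (1R,2S)-2-[5-allyl-2-(benzyloxy)-3-methoxyphenyl]-1-[4-(benzyloxy)-3-methoxyphenyl]propane-1,3-diol | COc1cc([C@H](O)[C@H](CO)c2cc(CC=C)cc(OC)c2OCc2ccccc2)ccc1OCc1ccccc1
F9 | step 7 | primary mono-TBS ether of F8 | COc1cc([C@H](O)[C@H](CO[Si](C)(C)C(C)(C)C)c2cc(CC=C)cc(OC)c2OCc2ccccc2)ccc1OCc1ccccc1
F10 | step 7 | C7-inverted 4-nitrobenzoate | COc1cc([C@@H](OC(=O)c3ccc(cc3)[N+](=O)[O-])[C@H](CO[Si](C)(C)C(C)(C)C)c2cc(CC=C)cc(OC)c2OCc2ccccc2)ccc1OCc1ccccc1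
F11 | step 7 | (1S,2S) alcohol with the primary TBS ether | COc1cc([C@@H](O)[C@H](CO[Si](C)(C)C(C)(C)C)c2cc(CC=C)cc(OC)c2OCc2ccccc2)ccc1OCc1ccccc1
F12 | step 10 | N,N-dimethyl-3-(arylmethyl)cyclobutan-1-iminium triflate | COc1cc([C@@H](O[Si](C)(C)C(C)(C)C)[C@H](CO[Si](C)(C)C(C)(C)C)c2cc(CC3CC(=[N+](C)C)C3)cc(OC)c2OCc2ccccc2)ccc1OCc1ccccc1.[O-]S(=O)(=O)C(F)(F)F
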